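The data were computed on assumed constants, and the scatter is random.

common to all: pre-initiator 0.5 mol%
- green: free monomer 0.68 mM; run made earlier
- blue: free monomer 4.5 mM; run made earlier
- dusk: free monomer 5.0 mM; time 5.0 min
- noon: free monomer 1.2 mM; time 5.0 min

| run | time / min | monomer in chains / % | free monomer / % |
|---|---|---|---|
| green | 0.500 | 20.3 | 78.4 |
| green | 1.00 | 27.2 | 71.7 |
| green | 1.50 | 30.8 | 72.5 |
| green | 2.00 | 31.1 | 69.5 |
| green | 2.50 | 29.4 | 71.2 |
| blue | 0.500 | 89.7 | 10.6 |
| blue | 1.00 | 89.0 | 11.4 |
| blue | 1.50 | 89.0 | 9.5 |
| blue | 2.00 | 89.4 | 11.5 |
| blue | 2.50 | 88.4 | 12.5 |

(standard deviation of a reading: 1 percentage point)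

- the average divides the monomer in chains by the number of chains begun, living and dead together
- the earlier runs do not show the number of chains; that part of a forecast is a guess

- which of the two ends with the longer chains by the average number of monomer units in a chain (chains begun, living or dead) ("neither" if they lie within 10%) (dusk / noon / neither)
- average number of monomer units in a chain (chains begun, living or dead) at the end, dusk
- average number of monomer units in a chain (chains begun, living or dead) at the end, noon

I start from amounts: the green run charges 0.68 mM of free monomer and the blue run 4.5 mM, yet each stops at nearly the same concentration of it. Green's readings from the second on average 0.484 mM, and blue's average 0.500 mM. I call their mean 0.492 mM the floor M*, the concentration of free monomer at which a flask stops changing, or equilibrium monomer concentration.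

The times form a ladder. On the first rung stands blue, already flat at its first reading, 0.500 min. Next comes green, still rising there and flat by about 1.50 min, which is later than blue. The top rung is the asked 5.0 min, longer than green needed. Noon's charge lies above green's and dusk's above blue's, so I expect both flasks to stand on the floor by then.

Let C be the charge and x the loading of pre-initiator. If each pre-initiator begins one chain, which the readings cannot show, the length is n = (C − M*)/(xC). My reckoning gives 180 for dusk and 118 for noon. The forecast names dusk, with 180 for dusk and 118 for noon, on the view that this “looks like a ceiling-type equilibrium”.

The flask gives dusk, with 181 for dusk and 121 for noon.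

    free monomer + living end → monomer in chains + living end, rate k1*[living end]*[free monomer] (k = 13000 M⁻¹ s⁻¹)
    free monomer + initiator → living end + monomer in chains (k = 1200 M⁻¹ s⁻¹)
    monomer in chains + living end → free monomer + living end, rate k3*[living end] as long as [monomer in chains] is above zero (k = 6.20 s⁻¹)
    pre-initiator → initiator (k = 3.60 s⁻¹)

The gap between the two flasks comes mainly from the difference in concentration of free monomer: noon without that difference gives 181 instead of 121. M* leaves 41.0% of noon's charge free, and noon holds 39.7% at 5.00 min. For a neighbour of noon charged with 0.72 mM at the same loading, M* leaves 68.3% free and gives a length of 63.4; that neighbour holds 66% free, with length 67.8.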